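**Assumption and corrections (chemistry only).** Atoms are numbered C1–O25 in the order of the target SMILES, which encodes 5S,7S,11R,13R,17S,19S,24R. The chain linking C13 to C24 in the 12-membered enol ether has nine atoms (C12, C11, C10, C9, C7, C5, C4, C3, C2), not ten. C13 of the enol ether is made deliberately as the 13S epimer instead of arising as one of two epimers. Both late epoxidations need the L-fructose-derived ketone (S,S-oxiranes), and the C24 reduction needs the (S)-oxazaborolidine (24R).

## Structural features

The target is a 14-membered carbocycle (C2–C5, C7, C9–C13, C19, C22–C24). It carries a trans-trisubstituted oxirane (C5–O6–C7, methyl C8), a 1,1-disubstituted alkene C1=C2 next to the secondary carbinol C24, and a δ-lactone (C11–C12–C13–O14–C15–C17) bridging C11 and C13. The stereocentres fall into three groups that cannot control one another: C17/C11/C13 on the lactone with the adjacent tertiary carbinol C19 (O21, methyl C20), the oxirane pair C5/C7, and C24 alone. O14 and O21 are anti across C13–C19, the pattern left when an E-alkene is epoxidised and opened with inversion at C13 by the C15 carboxyl; C5/C7 is the same alkene type left closed. Fragile groups are the oxirane (acid, transannular attack by O25 at C5), the allylic alcohol beside the exo-methylene, the tertiary alcohol and the epimerisable C17. The real difficulty is closing a 14-membered ring with two E-trisubstituted alkenes where the closing bond has no functional handle, while setting three remote stereo-groups by reagent control. The key step uses the fact that C24 (at ketone level) and the C13=C19 alkene are 1,5-related through C23–C22: once the C24 acid is tied to the C13 hydroxyl as a 12-membered lactone, its enol ether is the allyl vinyl ether C23=C24–O14–C13–C19=C22. The exo-methylene on C2 makes the rearranged ketone the enone needed for C24.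

## Logic of the disconnections

35 to 33: the lactone bond O14–C13, the tertiary C19–O21 bond and both oxirane C–O bonds are cut back to the two E-trisubstituted alkenes and the C15 acid. This removes four stereocentres and one ring at once. The forward step must epoxidise both alkenes with the same catalyst antipode, leave C1=C2 alone, and let the carboxylate open C13 in the 6-exo mode with inversion.

33 to 29: the C15 acid is traced to a silyl-protected primary alcohol and the C24 carbinol to a ketone. The stereocentre C24 disappears and the acid is masked against the earlier carbonyl chemistry. The forward steps need catalyst-controlled hydride delivery to an α-methylene ketone and oxidation of a primary alcohol beside a secondary allylic one.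

29 to 28: C22–C23 is cut and O14–C13 reconnected (retro-Claisen). A carbocycle without a handle at the closing bond becomes a 12-membered oxacycle closed through oxygen, and the C13=C19 alkene becomes an isopropenyl carbinol ether. The forward step must pass through the chair with C12 equatorial to give the E-alkene.

28 to 25: the C24=C23 enol ether is traced to the lactone carbonyl, and the ester bond C24–O14 is cut to a hydroxy acid. Ring closure is reduced to a lactonisation. The forward steps must methylenate a conjugated lactone and favour the 12-membered ring over oligomers.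

25 to 20: the C24 acid is traced to a PMB-protected 2-substituted allyl alcohol, and the C15 silyl ether/C13 carbinol pair to a δ-lactone (bond C15–O14). The lactone holds C11, C13 and C17 in one ring and tells the two oxygens apart by primary versus secondary. The forward steps need a selective silylation and a selective oxidation of the primary allylic alcohol.

20 to 15 + 11: C17–C18 (methyl) and C10–C11 are cut. Two stereocentres are reduced to the single centre C13 of an unsaturated lactone. The forward steps must add the C10 organometallic anti to the C13 substituent and methylate anti to the new C11 chain, and 1,4-addition must beat allylic substitution.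

15 to 12: the ring alkene C11=C17 is cut (metathesis), then the acrylate ester, then C12–C13 (allylation of an enal). This leaves one reagent-controlled stereocentre made from two commodity chemicals. The allylation must give the 13S alcohol.

11 to 5 + 6: C3–C4 is cut between an allylic bromide and the carbon terminus of a dianion that already carries C1, C2 and O-bearing C24. The forward step needs SN2 rather than SN2′ attack and then differentiation of the two chain ends.

5 to 1: C4–C5 and C7–C8 are cut back to a terminal alkyne. The E geometry of C5=C7 then follows from syn carbometalation with no olefination selectivity problem. The forward step needs regioselective methyl transfer to the internal alkyne carbon.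

## Other disconnections considered

Alternative 1: The cut runs through C4–C5 and C7–C8. Terminal alkyne A2 (C5≡C7 with the C9–C22 half, C11/C17 set) is methylaluminated syn with AlMe3/Cp2ZrCl2, transmetalated with ZnCl2 and coupled with primary iodide A3 under Pd2(dba)3/tricyclopentylphosphine to give acyclic triene A1 with all twenty carbons.
- In its favour: it is highly convergent. The E geometry comes from the same syn-carbometalation used in step 1 of the chosen route (equal on this point). C24 is configured in an open chain, which is better than a late reduction of a macrocyclic enone.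
- Against it here: the electrophile is an unactivated homoallylic iodide whose alkylpalladium intermediate can lose a β-hydrogen. The carbometalation must tolerate three silyl ethers and a PMB ether on advanced material. A1 is still acyclic, so the ring must then be closed at C22–C23 by an sp3–sp3 bond between termini that first need refunctionalising, and C13=C19 must be made separately.
- Comparison: structurally A1 solves the C5=C7 problem, which the chosen plan solves on a four-carbon alkyne, and leaves open ring closure and C13=C19, which the Claisen step solves together. Mechanistically it replaces a unimolecular pericyclic step with a demanding bimolecular cross-coupling. Step counts are probably close: it saves the C15 reduction–reoxidation but spends steps on orthogonal protection and end-group adjustment.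

Alternative 2: The cut is at C10–C11 and C17–C18. Grignard reagent A5 adds to 5,6-dihydro-2H-pyran-2-one A6 under CuBr·SMe2 and a chiral ferrocenyl diphosphine, and the magnesium enolate is methylated in the same flask to give trans lactone A4.
- In its favour: one catalytic step from a commercial lactone sets C11 and C17, which is better than steps 7–11 of the chosen route for the same pair. The trans relationship arises the same way (equal).
- Against it here: A4 leaves C13 as an unsubstituted CH2–O and C15 as the carbonyl, so the two ends need about five steps to differentiate and C13 comes out as two epimers. The chain ends at C4, so C3, C2, C1 and C24 must be added later. The enantioselectivity rests on a catalyst with a functionalised Grignard reagent.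
- Comparison: both are copper-mediated 1,4-additions followed by enolate methylation; they differ in the source of facial control (ligand versus the C13 substituent). The alternative is shorter up to the lactone and longer after it, so the totals are about equal. It does not address ring formation. The chosen plan gains a single defined C13 epimer for the key step.

Alternative 3: The cut is at C7–C9 in the ring. Seco compound A8 is hydroborated with 9-BBN at its only monosubstituted alkene (C9=C10), and the C9 borane couples with the C7 iodide under PdCl2(dppf), Ph3As and Cs2CO3 to close the 14-membered ring as A7.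
- In its favour: closure is mild and non-thermal, with retention of the alkenyl iodide geometry. C15 stays an ester, so the protection and reoxidation of steps 13, 20 and 21 are not needed (better). C24 is set by an open-chain oxirane (better).
- Against it here: both trisubstituted alkenes need separate stereoselective syntheses. The cyclisation depends on high dilution and on a borane that spares the oxirane and ester. The oxirane must later be isomerised toward C1 and not C3.
- Comparison: A7 and 30 are at a similar stage. Mechanistically it is a metal-mediated end-to-end C–C closure, against a C–O closure followed by a [3,3] shift that creates C13=C19 while it expands the ring. It saves three to four late steps but pays for them in making A8, so neither is clearly shorter.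

Key step: step 18

## Route

Step 1
Reactants: 1 tert-butyl(but-3-yn-1-yloxy)dimethylsilane
Product: 4 (2E)-5-[(tert-butyldimethylsilyl)oxy]-3-methylpent-2-en-1-ol, via alkenylalane 2 (not isolated), via lithium alanate 3 (not isolated)
Conditions: AlMe3, Cp2ZrCl2 (0.25 equiv), CH2Cl2, 0 °C → rt; n-BuLi, THF, −78 °C; (CH2O)n, → rt; aq. KNaC4H4O6
Reagents that add atoms: trimethylaluminium, C[Al](C)C; formaldehyde (as paraformaldehyde), C=O
Why: Negishi carboalumination adds CH3 and Al syn across the alkyne with methyl on the internal carbon, so 2 is E; the alanate 3 is hydroxymethylated with retention, which fixes C5=C7 with C4 and C9 trans.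

Step 2
Reactants: 4 (2E)-5-[(tert-butyldimethylsilyl)oxy]-3-methylpent-2-en-1-ol
Product: 5 {[(3E)-5-bromo-3-methylpent-3-en-1-yl]oxy}(tert-butyl)dimethylsilane
Conditions: CBr4, PPh3, 2,6-lutidine, CH2Cl2, −20 → 0 °C
Reagents that add atoms: tetrabromomethane, BrC(Br)(Br)Br
Why: Appel bromination displaces the oxyphosphonium ion at primary C4 by SN2; low temperature and a hindered base should suppress allylic transposition and silyl loss.

Step 3
Reactants: 5 {[(3E)-5-bromo-3-methylpent-3-en-1-yl]oxy}(tert-butyl)dimethylsilane; 6 2-methylprop-2-en-1-ol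
Product: 8 (5E)-8-[(tert-butyldimethylsilyl)oxy]-6-methyl-2-methylideneoct-5-en-1-ol, via dianion 7 (not isolated)
Conditions: 6 (2 equiv), n-BuLi (4 equiv), TMEDA, Et2O, 0 °C → rt; then 5, THF, −78 → 0 °C
Reagents that add atoms: none
Why: C-alkylation of the methallyl alcohol dianion with a primary allylic bromide; SN2 at C4 is expected because the SN2′ terminus C7 is fully substituted; this forms C3–C4 and brings in C1, C2 and C24 as a masked acrylic acid.

Step 4
Reactants: 8 (5E)-8-[(tert-butyldimethylsilyl)oxy]-6-methyl-2-methylideneoct-5-en-1-ol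
Product: 9 tert-butyl{[(3E)-8-[(4-methoxyphenyl)methoxy]-3-methyl-7-methylideneoct-3-en-1-yl]oxy}dimethylsilane
Conditions: NaH, PMBCl, Bu4NI (cat.), THF/DMF, 0 °C → rt
Reagents that add atoms: 4-methoxybenzyl chloride, COc1ccc(CCl)cc1
Why: Williamson etherification of the primary allylic alkoxide; the PMB ether survives every organometallic and hydride step and is removable beside silyl ethers.

Step 5
Reactants: 9 tert-butyl{[(3E)-8-[(4-methoxyphenyl)methoxy]-3-methyl-7-methylideneoct-3-en-1-yl]oxy}dimethylsilane
Product: 10 (3E)-8-[(4-methoxyphenyl)methoxy]-3-methyl-7-methylideneoct-3-en-1-ol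
Conditions: Bu4NF, THF, 0 °C → rt
Reagents that add atoms: none
Why: Fluoride cleavage of the primary silyl ether; PMB ether and both alkenes are inert.

Step 6
Reactants: 10 (3E)-8-[(4-methoxyphenyl)methoxy]-3-methyl-7-methylideneoct-3-en-1-ol
Product: 11 1-({[(5E)-8-bromo-6-methyl-2-methylideneoct-5-en-1-yl]oxy}methyl)-4-methoxybenzene
Conditions: CBr4, PPh3, CH2Cl2, 0 °C
Reagents that add atoms: tetrabromomethane, BrC(Br)(Br)Br
Why: Appel bromination of a primary homoallylic alcohol under neutral conditions; it gives the C10 bromide for the Grignard reagent.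

Step 7
Reactants: 12 2-methylprop-2-enal
Product: 13 (3S)-2-methylhexa-1,5-dien-3-ol
Conditions: (−)-Ipc2B(allyl), Et2O, −78 °C; then NaOH, H2O2, 0 °C → rt
Reagents that add atoms: (−)-B-allyldiisopinocampheylborane, C=CCB([C@@H]1C[C@@H]2C[C@H]([C@H]1C)C2(C)C)[C@@H]1C[C@@H]2C[C@H]([C@H]1C)C2(C)C
Why: Brown allylboration through a closed chair transition state; the reagent from (+)-α-pinene attacks the aldehyde face that gives the S carbinol when the carbonyl substituent outranks allyl, as isopropenyl does; this sets C13 and the enantiopurity of the whole series.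

Step 8
Reactants: 13 (3S)-2-methylhexa-1,5-dien-3-ol
Product: 14 (3S)-2-methylhexa-1,5-dien-3-yl prop-2-enoate
Conditions: acryloyl chloride, Et3N, DMAP (cat.), CH2Cl2, −20 → 0 °C
Reagents that add atoms: acryloyl chloride, C=CC(=O)Cl
Why: Standard O-acylation of a secondary allylic alcohol; the stereocentre is not touched.

Step 9
Reactants: 14 (3S)-2-methylhexa-1,5-dien-3-yl prop-2-enoate
Product: 15 (6S)-6-(prop-1-en-2-yl)-5,6-dihydro-2H-pyran-2-one
Conditions: second-generation Grubbs catalyst (H2IMes)(PCy3)Cl2Ru=CHPh (3 mol %), CH2Cl2 (10 mM), 40 °C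
Reagents that add atoms: none
Why: Ring-closing metathesis; the ruthenium carbene loads on the monosubstituted alkene and closes onto the acrylate to the six-membered lactone, while the 1,1-disubstituted isopropenyl group is a slow partner.

Step 10
Reactants: 11 1-({[(5E)-8-bromo-6-methyl-2-methylideneoct-5-en-1-yl]oxy}methyl)-4-methoxybenzene; 15 (6S)-6-(prop-1-en-2-yl)-5,6-dihydro-2H-pyran-2-one
Product: 18 (4R,6S)-4-[(3E)-8-[(4-methoxyphenyl)methoxy]-3-methyl-7-methylideneoct-3-en-1-yl]-6-(prop-1-en-2-yl)oxan-2-one, via Grignard reagent 16 (not isolated), via silyl ketene acetal 17 (not isolated)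
Conditions: 11, Mg, THF, rt; then CuBr·SMe2 (0.2 equiv), Me3SiCl, 15 (1.3 equiv), THF, −78 °C; 1 M HCl
Reagents that add atoms: none
Why: Copper-catalysed, chlorosilane-accelerated conjugate addition of a Grignard reagent to an unsaturated δ-lactone; attack at C11 is axial and anti to the pseudo-equatorial C13 substituent, giving the 4,6-trans lactone (11R); at −78 °C with silyl trapping, 1,4-addition should outrun substitution of the allylic lactone C–O bond.

Step 11
Reactants: 18 (4R,6S)-4-[(3E)-8-[(4-methoxyphenyl)methoxy]-3-methyl-7-methylideneoct-3-en-1-yl]-6-(prop-1-en-2-yl)oxan-2-one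
Product: 20 (3S,4R,6S)-4-[(3E)-8-[(4-methoxyphenyl)methoxy]-3-methyl-7-methylideneoct-3-en-1-yl]-3-methyl-6-(prop-1-en-2-yl)oxan-2-one, via lithium enolate 19 (not isolated)
Conditions: LiN(i-Pr)2, THF, −78 °C; MeI, −78 → −40 °C
Reagents that add atoms: iodomethane, CI
Why: Alkylation of a δ-lactone enolate anti to the adjacent C4 substituent gives the 3,4-trans product, which sets C17 (S) from C11.

Step 12
Reactants: 20 (3S,4R,6S)-4-[(3E)-8-[(4-methoxyphenyl)methoxy]-3-methyl-7-methylideneoct-3-en-1-yl]-3-methyl-6-(prop-1-en-2-yl)oxan-2-one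
Product: 21 (2S,3R,5S)-3-[(3E)-8-[(4-methoxyphenyl)methoxy]-3-methyl-7-methylideneoct-3-en-1-yl]-2,6-dimethylhept-6-ene-1,5-diol
Conditions: LiAlH4, THF, 0 °C; aq. KNaC4H4O6
Reagents that add atoms: none
Why: Hydride reduction of the lactone gives a primary alcohol at C15 and a secondary allylic alcohol at C13, which are easy to tell apart; fast reduction leaves C17 untouched.

Step 13
Reactants: 21 (2S,3R,5S)-3-[(3E)-8-[(4-methoxyphenyl)methoxy]-3-methyl-7-methylideneoct-3-en-1-yl]-2,6-dimethylhept-6-ene-1,5-diol
Product: 22 (3S,5R,6S)-7-[(tert-butyldimethylsilyl)oxy]-5-[(3E)-8-[(4-methoxyphenyl)methoxy]-3-methyl-7-methylideneoct-3-en-1-yl]-2,6-dimethylhept-1-en-3-ol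
Conditions: t-BuMe2SiCl (1.05 equiv), imidazole, CH2Cl2, −20 → 0 °C
Reagents that add atoms: tert-butyldimethylsilyl chloride, CC(C)(C)[Si](C)(C)Cl
Why: Silylation selective for the primary over the hindered secondary allylic hydroxyl; C15 is masked as a group inert to Cp2TiMe2, heat and borane.

Step 14
Reactants: 22 (3S,5R,6S)-7-[(tert-butyldimethylsilyl)oxy]-5-[(3E)-8-[(4-methoxyphenyl)methoxy]-3-methyl-7-methylideneoct-3-en-1-yl]-2,6-dimethylhept-1-en-3-ol
Product: 23 (5E,9R,11S)-9-[(2S)-1-[(tert-butyldimethylsilyl)oxy]propan-2-yl]-6,12-dimethyl-2-methylidenetrideca-5,12-diene-1,11-diol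
Conditions: DDQ, CH2Cl2/pH 7 buffer, 0 °C
Reagents that add atoms: none
Why: Oxidative cleavage of the electron-rich benzyl ether; the silyl ether, the unconjugated allylic alcohol and the alkenes should survive buffered DDQ.

Step 15
Reactants: 23 (5E,9R,11S)-9-[(2S)-1-[(tert-butyldimethylsilyl)oxy]propan-2-yl]-6,12-dimethyl-2-methylidenetrideca-5,12-diene-1,11-diol
Product: 25 (5E,9R,11S)-9-[(2S)-1-[(tert-butyldimethylsilyl)oxy]propan-2-yl]-11-hydroxy-6,12-dimethyl-2-methylidenetrideca-5,12-dienoic acid, via enal 24 (not isolated)
Conditions: TEMPO (0.2 equiv), PhI(OAc)2, CH2Cl2, 0 °C → rt; then NaClO2, NaH2PO4, 2-methylbut-2-ene, t-BuOH/H2O, 0 °C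
Reagents that add atoms: sodium chlorite, [Na+].[O-]Cl=O
Why: The oxoammonium oxidation is sterically selective for the unhindered primary allylic C24 alcohol over the secondary C13 alcohol; Pinnick oxidation then converts the 2-substituted acrolein into the α-methylene acid under buffered conditions.

Step 16
Reactants: 25 (5E,9R,11S)-9-[(2S)-1-[(tert-butyldimethylsilyl)oxy]propan-2-yl]-11-hydroxy-6,12-dimethyl-2-methylidenetrideca-5,12-dienoic acid
Product: 27 (6E,10R,12S)-10-[(2S)-1-[(tert-butyldimethylsilyl)oxy]propan-2-yl]-7-methyl-3-methylidene-12-(prop-1-en-2-yl)-1-oxacyclododec-6-en-2-one, via mixed anhydride 26 (not isolated)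
Conditions: 2-methyl-6-nitrobenzoic anhydride, DMAP, CH2Cl2 (2 mM final), rt, syringe-pump addition
Reagents that add atoms: none
Why: Shiina macrolactonisation activates the acid at room temperature, which suits a heat- and base-sensitive acrylic acid; high dilution favours the 12-membered ring, and the ester bond C24–O14 is the temporary tether.

Step 17
Reactants: 27 (6E,10R,12S)-10-[(2S)-1-[(tert-butyldimethylsilyl)oxy]propan-2-yl]-7-methyl-3-methylidene-12-(prop-1-en-2-yl)-1-oxacyclododec-6-en-2-one
Product: 28 (6E,10R,12S)-10-[(2S)-1-[(tert-butyldimethylsilyl)oxy]propan-2-yl]-7-methyl-2,3-dimethylidene-12-(prop-1-en-2-yl)-1-oxacyclododec-6-ene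
Conditions: Cp2TiMe2 (3 equiv), toluene/THF, 65 °C, dark; basic Al2O3 filtration
Reagents that add atoms: dimethyltitanocene, C[Ti](C)(C1C=CC=C1)C1C=CC=C1
Why: Petasis methylenation; the titanocene methylidene converts lactone carbonyls, conjugated ones included, into enol ethers under non-acidic conditions, creating the C24=C23 vinyl ether without touching the silyl ether or the alkenes.

Step 18
Reactants: 28 (6E,10R,12S)-10-[(2S)-1-[(tert-butyldimethylsilyl)oxy]propan-2-yl]-7-methyl-2,3-dimethylidene-12-(prop-1-en-2-yl)-1-oxacyclododec-6-ene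
Product: 29 (4E,7R,10E)-7-[(2S)-1-[(tert-butyldimethylsilyl)oxy]propan-2-yl]-4,10-dimethyl-14-methylidenecyclotetradeca-4,10-dien-1-one
Conditions: degassed toluene (5 mM), BHT (10 mol %), K2CO3-washed sealed tube, 120 °C
Reagents that add atoms: none
Why: The allyl vinyl ether C23=C24–O14–C13–C19=C22 undergoes a concerted suprafacial [3,3] shift: C22–C23 forms, O14–C13 breaks, and C13=C19 and the C24 carbonyl appear, driven by C=O formation and conjugation with C1=C2. The closest known type is the Claisen ring expansion of 2-methylene oxacycles bearing an alkenyl group next to oxygen, established for medium rings and applied here to 12 → 14. The 14-membered carbocycle is closed by ring enlargement by two carbons, not end to end: the new bond joins two exocyclic sp2 termini held in a six-membered chair fused to the O14–C13/C24 edge of the existing ring, so there is little entropic cost. No stereocentre is formed and C13 is erased. The selectivity needed is the E geometry of C13=C19, which requires the chair with C12 equatorial on C13. The axial alternative is penalised by the C19 methyl and by the C2 substituent on C24, and the nine-atom tether should span the equatorial arrangement. The second requirement is chemoselectivity over polymerisation and over a Cope shift of the C1=C2–C3–C4–C5=C7 diene, addressed by moderate temperature, dilution, a radical inhibitor and acid-free glass.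

Step 19
Reactants: 29 (4E,7R,10E)-7-[(2S)-1-[(tert-butyldimethylsilyl)oxy]propan-2-yl]-4,10-dimethyl-14-methylidenecyclotetradeca-4,10-dien-1-one
Product: 30 (1R,4E,7R,10E)-7-[(2S)-1-[(tert-butyldimethylsilyl)oxy]propan-2-yl]-4,10-dimethyl-14-methylidenecyclotetradeca-4,10-dien-1-ol
Conditions: (S)-2-methyl-CBS-oxazaborolidine (0.3 equiv), catecholborane, toluene, −78 °C; MeOH, aq. NaOH wash
Reagents that add atoms: none
Why: Corey–Bakshi–Shibata reduction; the ketone binds with the larger 1,1-disubstituted alkenyl group (C2) away from the catalyst, and hydride goes to the face that gives 24R, by analogy with aryl alkyl ketones; catecholborane at low temperature avoids hydroboration and 1,4-reduction.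

Step 20
Reactants: 30 (1R,4E,7R,10E)-7-[(2S)-1-[(tert-butyldimethylsilyl)oxy]propan-2-yl]-4,10-dimethyl-14-methylidenecyclotetradeca-4,10-dien-1-ol
Product: 31 (1R,4E,7R,10E)-7-[(2S)-1-hydroxypropan-2-yl]-4,10-dimethyl-14-methylidenecyclotetradeca-4,10-dien-1-ol
Conditions: Bu4NF, THF, 0 °C → rt
Reagents that add atoms: none
Why: Fluoride cleavage of the primary silyl ether; nothing else in the molecule is fluoride- or base-sensitive at this stage.

Step 21
Reactants: 31 (1R,4E,7R,10E)-7-[(2S)-1-hydroxypropan-2-yl]-4,10-dimethyl-14-methylidenecyclotetradeca-4,10-dien-1-ol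
Product: 33 (2S)-2-[(1R,3E,7R,11E)-7-hydroxy-4,12-dimethyl-8-methylidenecyclotetradeca-3,11-dien-1-yl]propanoic acid, via aldehyde 32 (not isolated)
Conditions: TEMPO (0.1 equiv), PhI(OAc)2 (1.1 equiv), CH2Cl2, 0 °C; then NaClO2, NaH2PO4, 2-methylbut-2-ene, t-BuOH/H2O, 0 °C
Reagents that add atoms: sodium chlorite, [Na+].[O-]Cl=O
Why: Steric discrimination by the oxoammonium ion favours the primary C15 alcohol over the secondary C24 alcohol; telescoping into the buffered Pinnick oxidation limits epimerisation of the α-methyl aldehyde at C17.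

Step 22
Reactants: 33 (2S)-2-[(1R,3E,7R,11E)-7-hydroxy-4,12-dimethyl-8-methylidenecyclotetradeca-3,11-dien-1-yl]propanoic acid
Product: 35 target CNP0262409.1 (5S,7S,11R,13R,17S,19S,24R), via bis-epoxy acid 34 (not isolated)
Conditions: L-fructose-derived Shi ketone (0.6 equiv), KHSO5 (as 2KHSO5·KHSO4·K2SO4, 3 equiv), K2CO3, Bu4NHSO4 (cat.), MeCN/CH2(OMe)2, aq. Na2B4O7 buffer pH 10.5, 0 °C; then NaH2PO4 to pH 5, CH2Cl2, rt
Reagents that add atoms: potassium peroxymonosulfate, [K+].[O-]S(=O)(=O)OO
Why: Shi epoxidation through the spiro transition state of the L-series dioxirane should give the S,S-oxirane at each E-trisubstituted alkene (5S,7S and 13S,19S), the mirror image of the R,R sense of the D-series ketone; the less electron-rich 1,1-disubstituted C1=C2 reacts more slowly. On mild acidification the C15 carboxyl opens the nearby oxirane at secondary C13 in the 6-exo mode with inversion (13S → 13R) and leaves O21 on C19 (S); the remote C5–C7 oxirane is untouched.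

## Compound list

1 | tert-butyl(but-3-yn-1-yloxy)dimethylsilane | C#CCCO[Si](C)(C)C(C)(C)C | starting material
2 | [(1E)-4-[(tert-butyldimethylsilyl)oxy]-2-methylbut-1-en-1-yl]dimethylalumane | C[Al](C)/C=C(\C)CCO[Si](C)(C)C(C)(C)C | intermediate
3 | lithium butyl[(1E)-4-[(tert-butyldimethylsilyl)oxy]-2-methylbut-1-en-1-yl]dimethylaluminate | [Li+].CCCC[Al-](C)(C)/C=C(\C)CCO[Si](C)(C)C(C)(C)C | intermediate
4 | (2E)-5-[(tert-butyldimethylsilyl)oxy]-3-methylpent-2-en-1-ol | OC/C=C(\C)CCO[Si](C)(C)C(C)(C)C | intermediate
5 | {[(3E)-5-bromo-3-methylpent-3-en-1-yl]oxy}(tert-butyl)dimethylsilane | BrC/C=C(\C)CCO[Si](C)(C)C(C)(C)C | intermediate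
6 | 2-methylprop-2-en-1-ol | CC(=C)CO | starting material
7 | dilithium dianion of 2-methylprop-2-en-1-ol (lithium 2-(lithiomethyl)prop-2-en-1-olate) | [Li]CC(=C)CO[Li] | intermediate
8 | (5E)-8-[(tert-butyldimethylsilyl)oxy]-6-methyl-2-methylideneoct-5-en-1-ol | C=C(CO)CC/C=C(\C)CCO[Si](C)(C)C(C)(C)C | intermediate
9 | tert-butyl{[(3E)-8-[(4-methoxyphenyl)methoxy]-3-methyl-7-methylideneoct-3-en-1-yl]oxy}dimethylsilane | C=C(COCc1ccc(OC)cc1)CC/C=C(\C)CCO[Si](C)(C)C(C)(C)C | intermediate
10 | (3E)-8-[(4-methoxyphenyl)methoxy]-3-methyl-7-methylideneoct-3-en-1-ol | C=C(COCc1ccc(OC)cc1)CC/C=C(\C)CCO | intermediate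
11 | 1-({[(5E)-8-bromo-6-methyl-2-methylideneoct-5-en-1-yl]oxy}methyl)-4-methoxybenzene | C=C(COCc1ccc(OC)cc1)CC/C=C(\C)CCBr | intermediate
12 | 2-methylprop-2-enal | CC(=C)C=O | starting material
13 | (3S)-2-methylhexa-1,5-dien-3-ol | C=CC[C@H](O)C(C)=C | intermediate
14 | (3S)-2-methylhexa-1,5-dien-3-yl prop-2-enoate | C=CC[C@H](OC(=O)C=C)C(C)=C | intermediate
15 | (6S)-6-(prop-1-en-2-yl)-5,6-dihydro-2H-pyran-2-one | C=C(C)[C@@H]1CC=CC(=O)O1 | intermediate
16 | {(3E)-8-[(4-methoxyphenyl)methoxy]-3-methyl-7-methylideneoct-3-en-1-yl}magnesium bromide | COc1ccc(COCC(=C)CC/C=C(\C)CC[Mg]Br)cc1 | intermediate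
17 | {[(2S,4R)-4-[(3E)-8-[(4-methoxyphenyl)methoxy]-3-methyl-7-methylideneoct-3-en-1-yl]-2-(prop-1-en-2-yl)-3,4-dihydro-2H-pyran-6-yl]oxy}trimethylsilane | COc1ccc(COCC(=C)CC/C=C(\C)CC[C@@H]2C[C@H](OC(O[Si](C)(C)C)=C2)C(C)=C)cc1 | intermediate
18 | (4R,6S)-4-[(3E)-8-[(4-methoxyphenyl)methoxy]-3-methyl-7-methylideneoct-3-en-1-yl]-6-(prop-1-en-2-yl)oxan-2-one | COc1ccc(COCC(=C)CC/C=C(\C)CC[C@@H]2C[C@H](OC(=O)C2)C(C)=C)cc1 | intermediate
19 | lithium enolate of 18 (lithium (2S,4R)-4-alkyl-2-(prop-1-en-2-yl)-3,4-dihydro-2H-pyran-6-olate) | COc1ccc(COCC(=C)CC/C=C(\C)CC[C@@H]2C[C@H](OC(O[Li])=C2)C(C)=C)cc1 | intermediate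
20 | (3S,4R,6S)-4-[(3E)-8-[(4-methoxyphenyl)methoxy]-3-methyl-7-methylideneoct-3-en-1-yl]-3-methyl-6-(prop-1-en-2-yl)oxan-2-one | COc1ccc(COCC(=C)CC/C=C(\C)CC[C@@H]2C[C@H](OC(=O)[C@H]2C)C(C)=C)cc1 | intermediate
21 | (2S,3R,5S)-3-[(3E)-8-[(4-methoxyphenyl)methoxy]-3-methyl-7-methylideneoct-3-en-1-yl]-2,6-dimethylhept-6-ene-1,5-diol | COc1ccc(COCC(=C)CC/C=C(\C)CC[C@@H]([C@H](C)CO)C[C@H](O)C(C)=C)cc1 | intermediate
22 | (3S,5R,6S)-7-[(tert-butyldimethylsilyl)oxy]-5-[(3E)-8-[(4-methoxyphenyl)methoxy]-3-methyl-7-methylideneoct-3-en-1-yl]-2,6-dimethylhept-1-en-3-ol | COc1ccc(COCC(=C)CC/C=C(\C)CC[C@@H]([C@H](C)CO[Si](C)(C)C(C)(C)C)C[C@H](O)C(C)=C)cc1 | intermediate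
23 | (5E,9R,11S)-9-[(2S)-1-[(tert-butyldimethylsilyl)oxy]propan-2-yl]-6,12-dimethyl-2-methylidenetrideca-5,12-diene-1,11-diol | OCC(=C)CC/C=C(\C)CC[C@@H]([C@H](C)CO[Si](C)(C)C(C)(C)C)C[C@H](O)C(C)=C | intermediate
24 | (5E,9R,11S)-9-[(2S)-1-[(tert-butyldimethylsilyl)oxy]propan-2-yl]-11-hydroxy-6,12-dimethyl-2-methylidenetrideca-5,12-dienal | O=CC(=C)CC/C=C(\C)CC[C@@H]([C@H](C)CO[Si](C)(C)C(C)(C)C)C[C@H](O)C(C)=C | intermediate
25 | (5E,9R,11S)-9-[(2S)-1-[(tert-butyldimethylsilyl)oxy]propan-2-yl]-11-hydroxy-6,12-dimethyl-2-methylidenetrideca-5,12-dienoic acid | OC(=O)C(=C)CC/C=C(\C)CC[C@@H]([C@H](C)CO[Si](C)(C)C(C)(C)C)C[C@H](O)C(C)=C | intermediate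
26 | mixed anhydride of 25 with 2-methyl-6-nitrobenzoic acid | Cc1cccc([N+](=O)[O-])c1C(=O)OC(=O)C(=C)CC/C=C(\C)CC[C@@H]([C@H](C)CO[Si](C)(C)C(C)(C)C)C[C@H](O)C(C)=C | intermediate
27 | (6E,10R,12S)-10-[(2S)-1-[(tert-butyldimethylsilyl)oxy]propan-2-yl]-7-methyl-3-methylidene-12-(prop-1-en-2-yl)-1-oxacyclododec-6-en-2-one | C=C1CC/C=C(\C)CC[C@@H]([C@H](C)CO[Si](C)(C)C(C)(C)C)C[C@@H](C(C)=C)OC1=O | intermediate
28 | (6E,10R,12S)-10-[(2S)-1-[(tert-butyldimethylsilyl)oxy]propan-2-yl]-7-methyl-2,3-dimethylidene-12-(prop-1-en-2-yl)-1-oxacyclododec-6-ene | C=C1CC/C=C(\C)CC[C@@H]([C@H](C)CO[Si](C)(C)C(C)(C)C)C[C@@H](C(C)=C)OC1=C | intermediate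
29 | (4E,7R,10E)-7-[(2S)-1-[(tert-butyldimethylsilyl)oxy]propan-2-yl]-4,10-dimethyl-14-methylidenecyclotetradeca-4,10-dien-1-one | C=C1CC/C=C(\C)CC[C@@H]([C@H](C)CO[Si](C)(C)C(C)(C)C)C/C=C(\C)CCC1=O | intermediate
30 | (1R,4E,7R,10E)-7-[(2S)-1-[(tert-butyldimethylsilyl)oxy]propan-2-yl]-4,10-dimethyl-14-methylidenecyclotetradeca-4,10-dien-1-ol | C=C1CC/C=C(\C)CC[C@@H]([C@H](C)CO[Si](C)(C)C(C)(C)C)C/C=C(\C)CC[C@H]1O | intermediate
31 | (1R,4E,7R,10E)-7-[(2S)-1-hydroxypropan-2-yl]-4,10-dimethyl-14-methylidenecyclotetradeca-4,10-dien-1-ol | C=C1CC/C=C(\C)CC[C@@H]([C@H](C)CO)C/C=C(\C)CC[C@H]1O | intermediate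
32 | (2S)-2-[(1R,3E,7R,11E)-7-hydroxy-4,12-dimethyl-8-methylidenecyclotetradeca-3,11-dien-1-yl]propanal | C=C1CC/C=C(\C)CC[C@@H]([C@H](C)C=O)C/C=C(\C)CC[C@H]1O | intermediate
33 | (2S)-2-[(1R,3E,7R,11E)-7-hydroxy-4,12-dimethyl-8-methylidenecyclotetradeca-3,11-dien-1-yl]propanoic acid | C=C1CC/C=C(\C)CC[C@@H]([C@H](C)C(=O)O)C/C=C(\C)CC[C@H]1O | intermediate
34 | bis-epoxy acid: 33 with (5S,7S)- and (13S,19S)-oxiranes on the former C5=C7 and C13=C19 alkenes (target numbering; 11R,17S,24R unchanged) | C=C1CC[C@@H]2O[C@@]2(C)CC[C@@H]([C@H](C)C(=O)O)C[C@@H]2O[C@@]2(C)CC[C@H]1O | intermediate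
35 | target CNP0262409.1: 14-membered carbocycle with (5S,7S)-oxirane, δ-lactone O14–C15(=O) bridging C13 and C11 (11R,13R,17S), tertiary carbinol 19S, exo-methylene C1=C2 and 24R carbinol | C=C1CC[C@@H]2O[C@@]2(C)CC[C@@H]2C[C@@H](OC(=O)[C@H]2C)[C@@](C)(O)CC[C@H]1O | target

## Step count and least certain steps

Total step count: 22. Longest linear sequence: 19 steps (steps 1–6, then 10–22, from 1); the lactone branch (steps 7–9) joins at step 10.

**Step 18 (key step).** The most likely failure is thermal consumption of material. The cross-conjugated dienyl ether and the α-methylene ketone can polymerise or dimerise, and the C1=C2–C3–C4–C5=C7 diene can undergo a Cope shift at the temperature the Claisen needs. A second risk is leakage through the arrangement with C12 axial, giving the Z alkene, if the tether strains the chair. Fallback: from 28, treatment with i-Bu3Al in CH2Cl2 at −78 → 0 °C promotes the rearrangement by coordination to O14 and reduces the new ketone in the same flask by β-hydride transfer, so the enone never accumulates. This gives 30 together with its C24 epimer, (1S,4E,7R,10E)-alcohol F1. Oxidation of the mixture with Dess–Martin periodinane at 0 °C returns to the route at 29.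

**Step 22.** The most likely failure is loss of facial control at one of the two alkenes, because the macrocycle presents one face preferentially and may oppose the ketone (mismatched case). The free C24 hydroxyl adds risk: it can assist oxidation of C1=C2 and can open the C5–C7 oxirane transannularly at C5 during acidification. Fallback: from 30, i-Pr3SiOTf/2,6-lutidine gives the 24-O-triisopropylsilyl ether F2. PPTS in MeOH removes only the primary silyl ether, giving alcohol F3. The oxidation of step 21 gives acid F4, now with no competing secondary alcohol. Epoxidation and lactonisation as in step 22 give the silylated target F5, and buffered Bu4NF/AcOH returns to the route at 35. The silyl ether removes the hydroxyl participation and changes the ring conformation offered to the dioxirane.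

**Step 17.** The most likely failure is unselective or incomplete methylenation: the titanium carbene can engage the electron-poor exo-methylene, and the acid-labile dienyl ether can hydrolyse on isolation. Fallback: from 27, conjugate addition of PhSH (Et3N cat., CH2Cl2) masks the acrylate as the phenylthio adduct F6 (C2 epimers, irrelevant). Cp2TiMe2 then methylenates a saturated lactone to enol ether F7. Thermolysis as in step 18 gives the 2-(phenylthiomethyl) ketone F8. NaIO4 oxidation gives sulfoxide F9, and warming in toluene at 80 °C over CaCO3 eliminates it, returning to the route at 29. This detour also keeps the diene and the enone out of the hot Claisen step.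

**Step 16.** The most likely failure is intermolecular acylation to cyclic dimer and oligomers, because the hindered secondary allylic hydroxyl is acylated slowly and the 12-membered ring has transannular strain. Fallback: from 25, a Mitsunobu macrolactonisation (PPh3, diisopropyl azodicarboxylate, toluene, high dilution) activates the alcohol instead of the acid and closes the same C24–O14 bond with inversion, giving the 13R-epimeric macrolactone F10. Because C13 becomes trigonal in the key step, F10 is methylenated as in step 17 to the 13R-epimeric enol ether F11, whose thermolysis returns to the route at 29.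

**Step 10.** The most likely failure is copper-mediated allylic substitution at C22, with the lactone carboxylate as leaving group, competing with 1,4-addition; erosion of the trans selectivity is a second risk. Fallback: Grignard reagent 16 is added to 5,6-dihydro-2H-pyran-2-one F12 under CuBr·SMe2 and a chiral ferrocenyl diphosphine (the ligand antipode that gives 4R), and the enolate is trapped with MeI to give the (3S,4R)-lactone F13. AlMe3/MeNHOMe·HCl opens it to the hydroxy Weinreb amide F14, and Dess–Martin oxidation gives aldehyde F15. Isopropenylmagnesium bromide (from 2-bromopropene) at −78 °C followed by acidic work-up closes the lactone and returns to the route at 20, formed together with its C6 epimer F16. F16 can be carried along, since C13 is erased in step 18, or separated.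

## Further compounds

F1 | step 18 | (1S,4E,7R,10E)-7-[(2S)-1-[(tert-butyldimethylsilyl)oxy]propan-2-yl]-4,10-dimethyl-14-methylidenecyclotetradeca-4,10-dien-1-ol (C24 epimer of 30) | C=C1CC/C=C(\C)CC[C@@H]([C@H](C)CO[Si](C)(C)C(C)(C)C)C/C=C(\C)CC[C@@H]1O
F2 | step 22 | 24-O-triisopropylsilyl ether of 30 | C=C1CC/C=C(\C)CC[C@@H]([C@H](C)CO[Si](C)(C)C(C)(C)C)C/C=C(\C)CC[C@H]1O[Si](C(C)C)(C(C)C)C(C)C
F3 | step 22 | 24-O-triisopropylsilyl ether of 31 (free C15 alcohol) | C=C1CC/C=C(\C)CC[C@@H]([C@H](C)CO)C/C=C(\C)CC[C@H]1O[Si](C(C)C)(C(C)C)C(C)C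
F4 | step 22 | 24-O-triisopropylsilyl ether of 33 | C=C1CC/C=C(\C)CC[C@@H]([C@H](C)C(=O)O)C/C=C(\C)CC[C@H]1O[Si](C(C)C)(C(C)C)C(C)C
F5 | step 22 | 24-O-triisopropylsilyl ether of 35 | C=C1CC[C@@H]2O[C@@]2(C)CC[C@@H]2C[C@@H](OC(=O)[C@H]2C)[C@@](C)(O)CC[C@H]1O[Si](C(C)C)(C(C)C)C(C)C
F6 | step 17 | phenylthio adduct of 27 (3-[(phenylsulfanyl)methyl] macrolactone, C2 epimers) | c1ccccc1SCC1CC/C=C(\C)CC[C@@H]([C@H](C)CO[Si](C)(C)C(C)(C)C)C[C@@H](C(C)=C)OC1=O
F7 | step 17 | 2-methylidene enol ether of F6 | c1ccccc1SCC1CC/C=C(\C)CC[C@@H]([C@H](C)CO[Si](C)(C)C(C)(C)C)C[C@@H](C(C)=C)OC1=C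
F8 | step 17 | 14-[(phenylsulfanyl)methyl] analogue of 29 (C2 epimers) | c1ccccc1SCC1CC/C=C(\C)CC[C@@H]([C@H](C)CO[Si](C)(C)C(C)(C)C)C/C=C(\C)CCC1=O
F9 | step 17 | sulfoxide of F8 | O=S(c1ccccc1)CC1CC/C=C(\C)CC[C@@H]([C@H](C)CO[Si](C)(C)C(C)(C)C)C/C=C(\C)CCC1=O
F10 | step 16 | (6E,10R,12R)-epimer of 27 (13R in target numbering) | C=C1CC/C=C(\C)CC[C@@H]([C@H](C)CO[Si](C)(C)C(C)(C)C)C[C@H](C(C)=C)OC1=O
F11 | step 16 | (6E,10R,12R)-epimer of 28 | C=C1CC/C=C(\C)CC[C@@H]([C@H](C)CO[Si](C)(C)C(C)(C)C)C[C@H](C(C)=C)OC1=C
F12 | step 10 | 5,6-dihydro-2H-pyran-2-one | O=C1C=CCCO1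
F13 | step 10 | (3S,4R)-4-[(3E)-8-[(4-methoxyphenyl)methoxy]-3-methyl-7-methylideneoct-3-en-1-yl]-3-methyloxan-2-one | COc1ccc(COCC(=C)CC/C=C(\C)CC[C@@H]2CCOC(=O)[C@H]2C)cc1
F14 | step 10 | (2S,3R)-5-hydroxy-N-methoxy-3-[(3E)-8-[(4-methoxyphenyl)methoxy]-3-methyl-7-methylideneoct-3-en-1-yl]-N,2-dimethylpentanamide | COc1ccc(COCC(=C)CC/C=C(\C)CC[C@@H]([C@H](C)C(=O)N(C)OC)CCO)cc1
F15 | step 10 | (2S,3R)-N-methoxy-3-[(3E)-8-[(4-methoxyphenyl)methoxy]-3-methyl-7-methylideneoct-3-en-1-yl]-N,2-dimethyl-5-oxopentanamide | COc1ccc(COCC(=C)CC/C=C(\C)CC[C@@H]([C@H](C)C(=O)N(C)OC)CC=O)cc1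
F16 | step 10 | (3S,4R,6R)-epimer of 20 | COc1ccc(COCC(=C)CC/C=C(\C)CC[C@@H]2C[C@@H](OC(=O)[C@H]2C)C(C)=C)cc1
A1 | alternative 1 | acyclic C22-to-C23 triene with all twenty skeletal carbons | COc1ccc(COC[C@@H](O[Si](C)(C)C(C)(C)C)C(=C)CC/C=C(\C)CC[C@@H]([C@H](C)CO[Si](C(C)C)(C(C)C)C(C)C)C/C=C(\C)CO[Si](C)(C)C(C)(C)C)cc1
A2 | alternative 1 | terminal alkyne fragment (C5≡C7 to C22) | C#CCC[C@@H]([C@H](C)CO[Si](C(C)C)(C(C)C)C(C)C)C/C=C(\C)CO[Si](C)(C)C(C)(C)C
A3 | alternative 1 | C4 primary iodide fragment (C4 to C23) | COc1ccc(COC[C@@H](O[Si](C)(C)C(C)(C)C)C(=C)CCI)cc1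
A4 | alternative 2 | (3S,4R)-4-[(3E)-5-[(tert-butyldimethylsilyl)oxy]-3-methylpent-3-en-1-yl]-3-methyloxan-2-one | CC(C)(C)[Si](C)(C)OC/C=C(\C)CC[C@@H]1CCOC(=O)[C@H]1C
A5 | alternative 2 | [(3E)-5-[(tert-butyldimethylsilyl)oxy]-3-methylpent-3-en-1-yl]magnesium bromide | CC(C)(C)[Si](C)(C)OC/C=C(\C)CC[Mg]Br
A6 | alternative 2 | 5,6-dihydro-2H-pyran-2-one | O=C1C=CCCO1
A7 | alternative 3 | macrocyclic C24–C2 oxirane methyl ester | C[C@@]12CC/C=C(\C)CC[C@@H]([C@H](C)C(=O)OC)C/C=C(\C)CC[C@H]1O2
A8 | alternative 3 | seco alkenyl iodide with terminal alkene C9=C10 | C=C[C@@H]([C@H](C)C(=O)OC)C/C=C(\C)CC[C@H]1O[C@]1(C)CC/C=C(\C)I
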